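Assumption: the target has no stereocentre (it is achiral), so no enantiocontrol is needed; the only stereocentre on the route (C2 of flavanone 6) is racemic and is removed in the last step.

**Retrosynthetic overview**
1. The pyranone C-ring is made last: the flavone is taken back to its flavanone by removing the C2–C3 unsaturation.
2. The flavanone is cut at the O1–C2 bond (oxa-Michael) and the C2–C3 bond (aldol) into a symmetric 2,6-dihydroxy-3,4,5-trimethoxyacetophenone and unprotected syringaldehyde. Because the ketone is symmetric, either hydroxyl closes the ring and the other becomes the 5-OH.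
3. The two ortho C–O bonds of that acetophenone (future O1–C8a and C5–OH) are made together by a twofold ketone-directed C–H oxygenation of 3',4',5'-trimethoxyacetophenone.
4. Ring order: A- and B-rings are bought intact; the C-ring is closed in step 2 and aromatised in step 3; no protecting groups are used.

**Route**

Step 1
Reactants: 1 1-(3,4,5-trimethoxyphenyl)ethanone (3',4',5'-trimethoxyacetophenone)
Product: 3 1-(2,6-dihydroxy-3,4,5-trimethoxyphenyl)ethanone, via bis(trifluoroacetate) ester 2 (not isolated)
Conditions: Pd(O2CCF3)2 (10 mol %), K2S2O8 (4.4 equiv, two portions), TFA/TFAA 9:1, 50 °C, 24 h; then H2O/THF, rt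
Reagents that add atoms: trifluoroacetic acid, OC(=O)C(F)(F)F (source of both new oxygen atoms)
Why: Proposed new method: a twofold ketone-directed Pd(II)/Pd(IV) ortho-C–H oxygenation run to completion in one flask, in which the acetyl oxygen binds electrophilic Pd(II) trifluoroacetate, palladation occurs at the flanking C–H (also the most nucleophilic ring position, ortho and para to two methoxy groups), persulfate oxidises the palladacycle to Pd(IV) and C–O reductive elimination gives the aryl trifluoroacetate; since TFAA keeps the first phenol capped as a non-chelating, oxidation-resistant ester, the carbonyl remains free to direct a second, symmetry-equivalent palladation at C6, and mild hydrolysis then releases both hydroxyls; the closest known reaction type is the Pd(II)- or Ru(II)-catalysed ketone-directed mono-ortho-hydroxylation of aryl ketones in TFA/TFAA, which has not been shown to install both ortho oxygens of a 3,4,5-trialkoxyaryl ketone.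

Step 2
Reactants: 3 1-(2,6-dihydroxy-3,4,5-trimethoxyphenyl)ethanone; 4 syringaldehyde (4-hydroxy-3,5-dimethoxybenzaldehyde)
Product: 6 rac-5-hydroxy-2-(4-hydroxy-3,5-dimethoxyphenyl)-6,7,8-trimethoxychroman-4-one, via 2',6'-dihydroxychalcone 5 (not isolated)
Conditions: pyrrolidine (1.5 equiv), EtOH, reflux, 24 h; then AcOH
Reagents that add atoms: none
Why: Kabbe-type amine-mediated Claisen–Schmidt condensation, in which pyrrolidine turns the aldehyde into an iminium ion that stays electrophilic despite the free para-hydroxyl, the methyl ketone adds and eliminates to the (E)-chalcone, and one of the two equivalent ortho-hydroxyls closes the ring by 6-endo oxa-Michael addition (O1–C2 bond) while the other remains as the chelated 5-OH; the new C2 stereocentre forms as a racemate and is removed in step 3.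

Step 3
Reactants: 6 rac-5-hydroxy-2-(4-hydroxy-3,5-dimethoxyphenyl)-6,7,8-trimethoxychroman-4-one
Product: 7 5,4'-dihydroxy-6,7,8,3',5'-pentamethoxyflavone [5-hydroxy-2-(4-hydroxy-3,5-dimethoxyphenyl)-6,7,8-trimethoxy-4H-chromen-4-one]
Conditions: I2 (0.2 equiv), DMSO, 120 °C, 3 h; then aq Na2S2O3
Reagents that add atoms: none
Why: Iodine/DMSO dehydrogenation of a flavanone, in which C3 iodination of the enolised ketone and loss of HI give the flavone while DMSO reoxidises HI to I2; the C2 stereocentre is erased, and ring iodination is blocked because the A-ring is fully substituted and both positions ortho to the 4'-OH carry methoxy groups.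

**Compound list**
1 | 1-(3,4,5-trimethoxyphenyl)ethanone (3',4',5'-trimethoxyacetophenone) | CC(=O)c1cc(OC)c(OC)c(OC)c1 | starting material
2 | 2-acetyl-4,5,6-trimethoxy-1,3-phenylene bis(trifluoroacetate) | CC(=O)c1c(OC(=O)C(F)(F)F)c(OC)c(OC)c(OC)c1OC(=O)C(F)(F)F | intermediate
3 | 1-(2,6-dihydroxy-3,4,5-trimethoxyphenyl)ethanone | CC(=O)c1c(O)c(OC)c(OC)c(OC)c1O | intermediate
4 | syringaldehyde (4-hydroxy-3,5-dimethoxybenzaldehyde) | COc1cc(C=O)cc(OC)c1O | starting material
5 | (E)-1-(2,6-dihydroxy-3,4,5-trimethoxyphenyl)-3-(4-hydroxy-3,5-dimethoxyphenyl)prop-2-en-1-one | COc1cc(/C=C/C(=O)c2c(O)c(OC)c(OC)c(OC)c2O)cc(OC)c1O | intermediate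
6 | rac-5-hydroxy-2-(4-hydroxy-3,5-dimethoxyphenyl)-6,7,8-trimethoxychroman-4-one (racemic at C2) | COc1cc(C2CC(=O)c3c(O)c(OC)c(OC)c(OC)c3O2)cc(OC)c1O | intermediate
7 | 5,4'-dihydroxy-6,7,8,3',5'-pentamethoxyflavone (achiral) | COc1cc(-c2cc(=O)c3c(O)c(OC)c(OC)c(OC)c3o2)cc(OC)c1O | target

**Totals**
Total step count: 3. Longest linear sequence: 3 steps (1 → 3 → 6 → 7); syringaldehyde 4 enters at step 2.

**Three steps most likely to fail**

Step 1 (highest risk; the proposed new step). The reaction may stop at the mono-phenol, or persulfate may oxidise the electron-rich ring by single-electron transfer instead of the palladacycle. The fallback uses only known chemistry and sets out from 1. Electrophilic ring bromination with NBS (2.2 equiv, MeCN, rt to 50 °C) at the two activated ortho positions gives 1-(2,6-dibromo-3,4,5-trimethoxyphenyl)ethanone F1. Copper-catalysed Ullmann-type hydroxylation (CuI, 8-hydroxyquinoline, KOH, DMSO/H2O, 110 °C, acidic work-up) then replaces both bromides by hydroxyl and comes back to the route at 3.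

Step 2. The hindered, doubly chelated methyl ketone and the three free phenols may make the condensation slow or give chalcone/flavanone mixtures. The fallback sets out from 3 and switches to a protected aldehyde and enolate chemistry. Classical hydroxide Claisen–Schmidt condensation (KOH, EtOH, rt) with commercial 4-(benzyloxy)-3,5-dimethoxybenzaldehyde, which carries no deactivating phenoxide, gives (E)-3-[4-(benzyloxy)-3,5-dimethoxyphenyl]-1-(2,6-dihydroxy-3,4,5-trimethoxyphenyl)prop-2-en-1-one F2. NaOAc in refluxing EtOH isomerises it to rac-2-[4-(benzyloxy)-3,5-dimethoxyphenyl]-5-hydroxy-6,7,8-trimethoxychroman-4-one F3. Hydrogenolysis (H2, Pd/C, EtOAc) removes the benzyl group and comes back to the route at 6.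

Step 3. The free triphenol may decompose or ring-open at 120 °C in I2/DMSO. The fallback avoids any dehydrogenation by building the C-ring at the flavone oxidation level; it sets out from 3. Commercial 4-(benzyloxy)-3,5-dimethoxybenzoic acid is converted with oxalyl chloride/cat. DMF into 4-(benzyloxy)-3,5-dimethoxybenzoyl chloride F4. Baker–Venkataraman-type C-acylation of the polylithiated ketone (3, LiHMDS 4.5 equiv, THF, −78 °C, then F4) gives 1-[4-(benzyloxy)-3,5-dimethoxyphenyl]-3-(2,6-dihydroxy-3,4,5-trimethoxyphenyl)propane-1,3-dione F5. Acid cyclodehydration (AcOH, cat. H2SO4, 95 °C) closes it to 2-[4-(benzyloxy)-3,5-dimethoxyphenyl]-5-hydroxy-6,7,8-trimethoxy-4H-chromen-4-one F6. Hydrogenolysis (H2, Pd/C, EtOAc/MeOH) comes back to the route at 7.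

**Further compounds**
F1 | step 1 | 1-(2,6-dibromo-3,4,5-trimethoxyphenyl)ethanone | CC(=O)c1c(Br)c(OC)c(OC)c(OC)c1Br
F2 | step 2 | (E)-3-[4-(benzyloxy)-3,5-dimethoxyphenyl]-1-(2,6-dihydroxy-3,4,5-trimethoxyphenyl)prop-2-en-1-one | COc1cc(/C=C/C(=O)c2c(O)c(OC)c(OC)c(OC)c2O)cc(OC)c1OCc1ccccc1
F3 | step 2 | rac-2-[4-(benzyloxy)-3,5-dimethoxyphenyl]-5-hydroxy-6,7,8-trimethoxychroman-4-one (racemic at C2) | COc1cc(C2CC(=O)c3c(O)c(OC)c(OC)c(OC)c3O2)cc(OC)c1OCc1ccccc1
F4 | step 3 | 4-(benzyloxy)-3,5-dimethoxybenzoyl chloride | COc1cc(C(=O)Cl)cc(OC)c1OCc1ccccc1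
F5 | step 3 | 1-[4-(benzyloxy)-3,5-dimethoxyphenyl]-3-(2,6-dihydroxy-3,4,5-trimethoxyphenyl)propane-1,3-dione | COc1cc(C(=O)CC(=O)c2c(O)c(OC)c(OC)c(OC)c2O)cc(OC)c1OCc1ccccc1
F6 | step 3 | 2-[4-(benzyloxy)-3,5-dimethoxyphenyl]-5-hydroxy-6,7,8-trimethoxy-4H-chromen-4-one | COc1cc(-c2cc(=O)c3c(O)c(OC)c(OC)c(OC)c3o2)cc(OC)c1OCc1ccccc1
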